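(The earlier runs and the new flask were generated by integration on assumed constants; the scatter is artificial.)

Time is common ground here: our flask is asked about at 25 min, and the spring and noon runs were last read at 25.0 min and 25.0 min, so we can hold it against them without extrapolating in time, by counting turnovers, the turnover number: product made per catalyst charged.

| flask | solid substrate | free catalyst | remark | time |
|---|---|---|---|---|
| spring | 0.31 M | 0.5 mol% | run made earlier |  |
| noon | 0.69 M | 0.5 mol% | run made earlier |  |
| flask | 0.46 M | 0.5 mol% |  | 25 min |

| run | time / min | solid substrate / % | starting material / % | catalyst intermediate A / % | product / % | catalyst intermediate B / % |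
|---|---|---|---|---|---|---|
| spring | 1.33 | 85.2 | 14.1 | 0.8 | 2.0 | 1.0 |
| spring | 4.00 | 56.2 | 33.8 | 0.1 | 8.6 | 0.2 |
| spring | 8.00 | 27.3 | 51.6 | 0 | 20.4 | 0.9 |
| spring | 10.0 | 13.6 | 59.5 | 0 | 27.4 | 1.1 |
| spring | 15.0 | 0 | 57.6 | 0.1 | 39.1 | 0 |
| spring | 20.0 | 0.5 | 45.6 | 0 | 52.9 | 0.9 |
| spring | 25.0 | 0 | 34.9 | 1.9 | 64.2 | 0.4 |
| noon | 4.00 | 79.6 | 12.8 | 0.6 | 6.5 | 0 |
| noon | 8.00 | 64.1 | 22.7 | 0 | 12.6 | 0 |
| noon | 10.0 | 57.8 | 22.6 | 0.8 | 17.4 | 0 |
| noon | 15.0 | 41.9 | 28.0 | 0 | 29.9 | 1.2 |
| noon | 20.0 | 33.5 | 29.1 | 0 | 37.4 | 0 |
| noon | 25.0 | 22.1 | 31.7 | 0 | 44.9 | 0.8 |

(readings scatter by 1 percentage point)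

- solid, in amounts per volume of the solution: solid substrate
- the numbers in the tables scatter by 1 percentage point (one standard deviation)
- at the start none of the solid substrate is in solution
- starting material means what is dissolved; the solid is not counted in it

* the largest share of what was charged as solid substrate, at 25 min belongs to (product / starting material / catalyst intermediate A / catalyst intermediate B)
* the largest share itself, whichever of these holds it, in percent of the solid substrate charged

Both runs carry the same loading, 0.5 mol%, so the product share is the count times the loading, and the two runs end apart as their counts do. Spring's 64.2% is 128 turnovers, on average one per 11.7 s, while noon's 44.9% is 89.8, one per 16.7 s. Noon did make more product than spring in molar terms, 0.310 M against 0.199 M, but it shared that among 2.23 times the catalyst, so each catalyst turned fewer times.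

Between these runs, we read the count as falling with c(solid substrate) to the power 0.447, the turnover slope, a reading that carries the scatter of its two points. At our flask's 0.46 M the slope gives 108 turnovers, so 54.0% product by our reckoning. That exceeds the 46.0% left for everything else together, so by this estimate we expect product to lead.

The forecast gives product at 54%, holding that “The rate is nearly zero order in starting material”.

The flask gives product at 56.2%, which is 112 turnovers against our 108, with starting material at 43.3%.

    solid substrate ⇌ starting material, rate k1*(cs1 - [starting material]) while solid is left; crystals form when [starting material] > cs1 (solubility = 0.320 M, k = 0.130 /min)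
    2 catalyst intermediate B ⇌ resting dimer, settled at all times (K = 1300 /M)
    catalyst intermediate A → catalyst intermediate B (k = 1500 /min)
    catalyst intermediate B ⇌ free catalyst + product (K = 0.200 M, k = 20.0 /min)
    starting material + free catalyst → catalyst intermediate A (k = 220 /M/min)

In our flask at 25.0 min the resting dimer, the catalyst's resting state, holds 59.2% of the catalyst charged, each dimer counted as two, against 31.5% as catalyst intermediate B and 9.03% as free catalyst. A further flask with 0.28 M of solid substrate, at the same loading and time, gets 134 turnovers from the slope, so 67.0% product, and that flask holds 65.5%.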